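In a one-step world every partner fed would leave as target, and each flask would stop at its charge of partner, the limiting reagent below one equivalent; the two earlier runs refuse that world.

| flask | substrate | partner | free catalyst | remark | time |
|---|---|---|---|---|---|
| Thursday's | 14 mM | 0.31 equiv (fed, over 50 min) | 2.5 mol% | run made earlier |  |
| Sunday's | 14 mM | 2 equiv (fed, over 50 min) | 2.5 mol% | run made earlier |  |
| summer | 14 mM | 0.700 equiv (fed, over 50 min) | 2.5 mol% |  | 1.0 h |
| noon | 14 mM | 1.05 equiv (fed, over 50 min) | 2.5 mol% |  | 1.0 h |
| dusk | 14 mM | 2.10 equiv (fed, over 50 min) | 2.5 mol% |  | 1.0 h |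
| autumn | 14 mM | 0.350 equiv (fed, over 50 min) | 2.5 mol% |  | 1.0 h |
| midnight | 14 mM | 3.20 equiv (fed, over 50 min) | 2.5 mol% |  | 1.0 h |
| winter | 14 mM | 0.530 equiv (fed, over 50 min) | 2.5 mol% |  | 1.0 h |

| run | time / min | target / % | substrate / % |
|---|---|---|---|
| Thursday's | 8.00 | 0.9 | 96.4 |
| Thursday's | 15.0 | 2.9 | 95.0 |
| Thursday's | 20.0 | 5.6 | 92.4 |
| Thursday's | 30.0 | 9.5 | 88.5 |
| Thursday's | 40.0 | 13.4 | 83.0 |
| Sunday's | 8.00 | 6.8 | 89.9 |
| Sunday's | 15.0 | 18.6 | 78.4 |
| Sunday's | 20.0 | 27.4 | 69.7 |
| Sunday's | 30.0 | 46.6 | 52.0 |
| Sunday's | 40.0 | 64.9 | 33.3 |

(scatter of a reading: 0.5 percentage points)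



- all flasks from highest to lowest amount of target, in percent of the substrate charged, at 1.0 h (summer / noon / dusk / autumn / midnight / winter)
- the amount of target, in percent of the substrate charged of the flask you put first, at 1.0 h
- the amount of target, in percent of the substrate charged of the flask you put last, at 1.0 h

Thursday's run turns 63.0 % of its feed into target, reckoned as the mean slope between first and last reading over the feed rate, the partner yield, while Sunday's run by the same reckoning gives 45.4 %, lower than Thursday's, both being readings that carry the scatter. Multiplying yield by charge replaces the curve by its mean and pretends that target starts at once and stops with the feed, but Thursday's line reaches back to a lag of 5.70 min, shorter than the 10.0 min that follow the feed, so the tail can repay it.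

I hold Thursday's yield fixed across the plate, which gives 22.1 % for autumn and 66.2 % for noon, and for dusk 132 %, more than the substrate charged, so that dusk and midnight tie at the substrate's end. The forecast takes Sunday's drop seriously, saying “This suggests partner is lost to a competing path, partly second order”; it gives midnight > dusk > noon > summer > winter > autumn, with 98 % at the top and 21 % at the bottom, and puts noon near 55 and dusk near 93.

The flask gives midnight > dusk > noon > summer > winter > autumn, from 97.3 % in midnight to 21.2 % in autumn, with noon at 58.4 % and dusk at 90.7 %, so the forecast stands and my tie and my noon fall, while my view keeps autumn, which has turned 60.4 % of its partner charge into target against the 63.0 % read from Thursday's run.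

    substrate + free catalyst ⇌ catalyst intermediate A (K = 25.2 M⁻¹, k = 8.37 M⁻¹ s⁻¹)
    catalyst intermediate A → catalyst intermediate B (k = 11.0 s⁻¹)
    partner + catalyst intermediate B → catalyst intermediate C (k = 5.17 M⁻¹ s⁻¹)
    catalyst intermediate C → by-product + catalyst intermediate D (k = 0.129 s⁻¹)
    catalyst intermediate D → free catalyst + target (k = 0.108 s⁻¹)
    free catalyst + by-product ⇌ idle complex, settled at all times (K = 25.2 M⁻¹)
    partner → decomposed reagent (k = 0.00103 s⁻¹)

In autumn at 1.00 h, catalyst intermediate B, the resting state with 98.2 % of the catalyst, captures partner at a pseudo-first-order 0.00178 s⁻¹, faster than partner decomposes at 0.00103 s⁻¹, a capture share of 63.3 %. In dusk at that time the same form holds 36.3 % of the catalyst. For the neighbour of autumn with 0.210 equiv of partner, Thursday's yield gives 13.2 % of target, and the computed flask holds 12.9 % of target.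

(The data were computed on assumed constants; noise was put on by code.)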